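**Plan**

1. Retrosynthesis: the base-labile C3 stereocentre of the (3R)-isoflavanone 17 is removed first (C2–H/C3–H bonds), which leads back to the flat isoflavone 11.
2. In 11 the dihydropyran of ring B is cut at ArCH2–CH2 and O–CMe2 into isobutene and an ortho-quinone methide, and the C8–prenyl bond is cut back to an O7 1,1-dimethylallyl ether; both lead to daidzein.
3. Forward: daidzein → 7-O-propargylic ether → ortho-hydroxymethylation of ring B → semihydrogenation → one thermal operation (Claisen shift O7→C8, then ortho-quinone methide [4+2] with isobutene closes the chroman) → silylation → asymmetric reduction → re-oxidation → desilylation.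
4. Enabling feature: O4' and the C3' methylene sit ortho on ring B, so loss of water dearomatises it to the 1-oxadiene O=C4'–C3'=CH2; the isoflavone C3, para to O4', is sp2 and has no hydrogen, so no para-quinone methide can compete; the gem-dimethyl end of isobutene fixes C–C bonding at CH2 and C–O bonding at the tertiary carbon.
5. Stereochemistry: C3 (R) is set by RuCl[(R,R)-TsDPEN](p-cymene) transfer hydrogenation with dynamic kinetic resolution (cis-(3R,4R) alcohol); C4 is then re-oxidised under non-enolising conditions.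

Key step: step 4

Assumption: the catalyst sense in step 6 follows the usual aryl-ketone model, in which the (R,R) catalyst gives the (R)-carbinol; with cis-selective reduction this fixes C3 as (R).

**Route**

Step 1
Reactants: 1 daidzein; 2 3-chloro-3-methylbut-1-yne
Product: 3 3-(4-hydroxyphenyl)-7-[(2-methylbut-3-yn-2-yl)oxy]-4H-chromen-4-one
Conditions: K2CO3 (1.1 equiv), KI, CuI (cat.), acetone/DMF, 55 °C
Reagents that add atoms: 3-chloro-3-methylbut-1-yne (2), C#CC(C)(C)Cl
Why: Copper-assisted propargylic O-alkylation (Williamson-type ether synthesis), in which the 7-OH, para to the C4 carbonyl and the more acidic phenol, is the one deprotonated by one equivalent of carbonate, so the ether should form on ring A and leave the 4'-OH free.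

Step 2
Reactants: 3 3-(4-hydroxyphenyl)-7-[(2-methylbut-3-yn-2-yl)oxy]-4H-chromen-4-one; 4 formaldehyde (as paraformaldehyde)
Product: 6 3-[4-hydroxy-3-(hydroxymethyl)phenyl]-7-[(2-methylbut-3-yn-2-yl)oxy]-4H-chromen-4-one, via benzodioxaborin 5 (not isolated)
Conditions: PhB(OH)2, (CH2O)n, EtCO2H (cat.), PhMe/1,4-dioxane, 4 Å MS, 90 °C; then pinacol, THF, rt
Reagents that add atoms: formaldehyde (4), C=O
Why: Boronic-acid-templated ortho-specific hydroxymethylation of a phenol, in which the aryloxyboronate delivers formaldehyde to C3' through a six-membered transition state and the 1,3,2-benzodioxaborin 5 ties up the phenol oxygen so that a second hydroxymethylation at C5' is blocked, before transesterification with pinacol frees the salicyl alcohol.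

Step 3
Reactants: 6 3-[4-hydroxy-3-(hydroxymethyl)phenyl]-7-[(2-methylbut-3-yn-2-yl)oxy]-4H-chromen-4-one
Product: 7 3-[4-hydroxy-3-(hydroxymethyl)phenyl]-7-[(2-methylbut-3-en-2-yl)oxy]-4H-chromen-4-one
Conditions: H2 (1 atm), Pd/CaCO3 poisoned with Pb(OAc)2, quinoline, EtOAc, rt
Reagents that add atoms: none
Why: Lindlar semihydrogenation of the terminal alkyne should stop at the alkene on the poisoned catalyst and leave the chromone double bond and the benzylic alcohol untouched.

Step 4
Reactants: 7 3-[4-hydroxy-3-(hydroxymethyl)phenyl]-7-[(2-methylbut-3-en-2-yl)oxy]-4H-chromen-4-one; 8 isobutene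
Product: 11 3-(2,2-dimethyl-3,4-dihydro-2H-chromen-6-yl)-7-hydroxy-8-(3-methylbut-2-en-1-yl)-4H-chromen-4-one, via Claisen phenol 9 (not isolated), via ortho-quinone methide 10 (not isolated)
Conditions: isobutene (large excess, condensed), PhMe (high dilution), BHT (cat.), steel autoclave, 120 °C then 170 °C
Reagents that add atoms: isobutene (8), C=C(C)C
Why: At 120 °C the aryl 1,1-dimethylallyl ether on O7 should undergo the aromatic Claisen rearrangement ([3,3] shift to C8, the ortho carbon favoured by the higher C7–C8 bond order of the benzopyranone, then enolisation) to give 9; at 170 °C the salicyl alcohol of ring B should lose water to the ortho-quinone methide 10, whose O=C4'–C3'=CH2 oxadiene is captured by isobutene in an inverse-electron-demand hetero-Diels–Alder reaction that forms the ArCH2–CH2 and O–CMe2 bonds. The closest known reaction type is the thermal dehydration of 2-hydroxybenzyl alcohols to ortho-quinone methides and their [4+2] capture by unactivated 1,1-disubstituted alkenes to give 2,2-dialkylchromans. The dihydropyran ring closes by an intermolecular, concerted but asynchronous [4+2] cycloaddition (4π oxadiene plus 2π alkene, C–C bond formation running ahead of C–O), driven by rearomatisation of ring B. No stereocentre is created, because C3 of the isoflavone is still sp2. The step needs regioselectivity, which the polarisation of the partners secures (nucleophilic CH2 of isobutene to the electrophilic methide carbon, tertiary carbon to oxygen), and chemoselectivity for isobutene over the prenyl alkene and the phenols, which its large excess and the high dilution secure; the sp2 C3 para to O4' carries no hydrogen, so no para-quinone methide can form.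

Step 5
Reactants: 11 3-(2,2-dimethyl-3,4-dihydro-2H-chromen-6-yl)-7-hydroxy-8-(3-methylbut-2-en-1-yl)-4H-chromen-4-one; 12 tert-butyldimethylsilyl chloride
Product: 13 7-[(tert-butyldimethylsilyl)oxy]-3-(2,2-dimethyl-3,4-dihydro-2H-chromen-6-yl)-8-(3-methylbut-2-en-1-yl)-4H-chromen-4-one
Conditions: TBSCl, imidazole, DMF, rt
Reagents that add atoms: tert-butyldimethylsilyl chloride (12), CC(C)(C)[Si](C)(C)Cl
Why: Standard silylation of the only remaining hydroxyl, the acidic 7-OH, should mask the phenol against the later periodinane oxidation.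

Step 6
Reactants: 13 7-[(tert-butyldimethylsilyl)oxy]-3-(2,2-dimethyl-3,4-dihydro-2H-chromen-6-yl)-8-(3-methylbut-2-en-1-yl)-4H-chromen-4-one
Product: 15 (3R,4R)-7-[(tert-butyldimethylsilyl)oxy]-3-(2,2-dimethyl-3,4-dihydro-2H-chromen-6-yl)-8-(3-methylbut-2-en-1-yl)-3,4-dihydro-2H-chromen-4-ol, via racemic isoflavanone 14 (not isolated)
Conditions: RuCl[(R,R)-TsDPEN](p-cymene) (cat.), HCO2H/Et3N (5:2), EtOAc, 40 °C
Reagents that add atoms: none
Why: Noyori–Ikariya asymmetric transfer hydrogenation, in which Ru–H first adds in conjugate fashion to C2 to give racemic isoflavanone 14, whose C3 epimerises through the enol under Et3N (dynamic kinetic resolution) while the (R,R) catalyst reduces the (3R) ketone faster and delivers hydride to the C4 face that gives the cis-(3R,4R) alcohol, so both stereocentres are set under catalyst control and the isolated prenyl alkene is not touched.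

Step 7
Reactants: 15 (3R,4R)-7-[(tert-butyldimethylsilyl)oxy]-3-(2,2-dimethyl-3,4-dihydro-2H-chromen-6-yl)-8-(3-methylbut-2-en-1-yl)-3,4-dihydro-2H-chromen-4-ol
Product: 16 (3R)-7-[(tert-butyldimethylsilyl)oxy]-3-(2,2-dimethyl-3,4-dihydro-2H-chromen-6-yl)-8-(3-methylbut-2-en-1-yl)-2,3-dihydro-4H-chromen-4-one
Conditions: Dess–Martin periodinane, CH2Cl2, 0 °C to rt
Reagents that add atoms: none
Why: Dess–Martin oxidation of the benzylic secondary alcohol runs without base, so C3 should not enolise and should keep its (R) configuration while the C4 stereocentre is removed.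

Step 8
Reactants: 16 (3R)-7-[(tert-butyldimethylsilyl)oxy]-3-(2,2-dimethyl-3,4-dihydro-2H-chromen-6-yl)-8-(3-methylbut-2-en-1-yl)-2,3-dihydro-4H-chromen-4-one
Product: 17 (3R)-3-(2,2-dimethyl-3,4-dihydro-2H-chromen-6-yl)-7-hydroxy-8-(3-methylbut-2-en-1-yl)-2,3-dihydro-4H-chromen-4-one
Conditions: HF·pyridine, pyridine, THF, 0 °C
Reagents that add atoms: none
Why: Fluoride-driven cleavage of the aryl silyl ether in a weakly acidic, pyridine-buffered medium should free the phenol without a base able to enolise the ketone and without acid strong enough to cyclise the prenyl group onto O7, so (3R) is retained.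

**Compound list**

1 | daidzein, 7-hydroxy-3-(4-hydroxyphenyl)-4H-chromen-4-one | O=c1c(-c2ccc(O)cc2)coc2cc(O)ccc12 | starting material
2 | 3-chloro-3-methylbut-1-yne | C#CC(C)(C)Cl | starting material
3 | 3-(4-hydroxyphenyl)-7-[(2-methylbut-3-yn-2-yl)oxy]-4H-chromen-4-one | C#CC(C)(C)Oc1ccc2c(c1)occ(-c1ccc(O)cc1)c2=O | intermediate
4 | formaldehyde (used as paraformaldehyde) | C=O | starting material
5 | 7-[(2-methylbut-3-yn-2-yl)oxy]-3-(2-phenyl-4H-1,3,2-benzodioxaborinin-6-yl)-4H-chromen-4-one | C#CC(C)(C)Oc1ccc2c(c1)occ(-c1ccc3OB(c4ccccc4)OCc3c1)c2=O | intermediate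
6 | 3-[4-hydroxy-3-(hydroxymethyl)phenyl]-7-[(2-methylbut-3-yn-2-yl)oxy]-4H-chromen-4-one | C#CC(C)(C)Oc1ccc2c(c1)occ(-c1ccc(O)c(CO)c1)c2=O | intermediate
7 | 3-[4-hydroxy-3-(hydroxymethyl)phenyl]-7-[(2-methylbut-3-en-2-yl)oxy]-4H-chromen-4-one | C=CC(C)(C)Oc1ccc2c(c1)occ(-c1ccc(O)c(CO)c1)c2=O | intermediate
8 | isobutene, 2-methylprop-1-ene | C=C(C)C | starting material
9 | 7-hydroxy-3-[4-hydroxy-3-(hydroxymethyl)phenyl]-8-(3-methylbut-2-en-1-yl)-4H-chromen-4-one | CC(C)=CCc1c(O)ccc2c1occ(-c1ccc(O)c(CO)c1)c2=O | intermediate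
10 | 7-hydroxy-8-(3-methylbut-2-en-1-yl)-3-(3-methylidene-4-oxocyclohexa-1,5-dien-1-yl)-4H-chromen-4-one (ortho-quinone methide) | CC(C)=CCc1c(O)ccc2c1occ(C1=CC(=C)C(=O)C=C1)c2=O | intermediate
11 | 3-(2,2-dimethyl-3,4-dihydro-2H-chromen-6-yl)-7-hydroxy-8-(3-methylbut-2-en-1-yl)-4H-chromen-4-one | CC(C)=CCc1c(O)ccc2c1occ(-c1ccc3c(c1)CCC(C)(C)O3)c2=O | intermediate
12 | tert-butyldimethylsilyl chloride | CC(C)(C)[Si](C)(C)Cl | starting material
13 | 7-[(tert-butyldimethylsilyl)oxy]-3-(2,2-dimethyl-3,4-dihydro-2H-chromen-6-yl)-8-(3-methylbut-2-en-1-yl)-4H-chromen-4-one | CC(C)=CCc1c(O[Si](C)(C)C(C)(C)C)ccc2c1occ(-c1ccc3c(c1)CCC(C)(C)O3)c2=O | intermediate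
14 | racemic 7-[(tert-butyldimethylsilyl)oxy]-3-(2,2-dimethyl-3,4-dihydro-2H-chromen-6-yl)-8-(3-methylbut-2-en-1-yl)-2,3-dihydro-4H-chromen-4-one | CC(C)=CCc1c(O[Si](C)(C)C(C)(C)C)ccc2c1OCC(c1ccc3c(c1)CCC(C)(C)O3)C2=O | intermediate
15 | (3R,4R)-7-[(tert-butyldimethylsilyl)oxy]-3-(2,2-dimethyl-3,4-dihydro-2H-chromen-6-yl)-8-(3-methylbut-2-en-1-yl)-3,4-dihydro-2H-chromen-4-ol (aryl and OH cis) | CC(C)=CCc1c(O[Si](C)(C)C(C)(C)C)ccc2c1OC[C@@H](c1ccc3c(c1)CCC(C)(C)O3)[C@H]2O | intermediate
16 | (3R)-7-[(tert-butyldimethylsilyl)oxy]-3-(2,2-dimethyl-3,4-dihydro-2H-chromen-6-yl)-8-(3-methylbut-2-en-1-yl)-2,3-dihydro-4H-chromen-4-one | CC(C)=CCc1c(O[Si](C)(C)C(C)(C)C)ccc2c1OC[C@@H](c1ccc3c(c1)CCC(C)(C)O3)C2=O | intermediate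
17 | (3R)-3-(2,2-dimethyl-3,4-dihydro-2H-chromen-6-yl)-7-hydroxy-8-(3-methylbut-2-en-1-yl)-2,3-dihydro-4H-chromen-4-one | CC(C)=CCc1c(O)ccc2c1OC[C@@H](c1ccc3c(c1)CCC(C)(C)O3)C2=O | target

Total step count: 8
Longest linear sequence: 8 steps (1 to 17)

**Steps most likely to fail**

Step 4. The ortho-quinone methide may condense with the phenolic rings of other molecules faster than the weakly nucleophilic alkene captures it. The freshly formed ortho-prenylphenol may also cyclise or rearrange further at the temperature needed, and some of the allyl group may migrate to C6 instead of C8. The fallback builds the chroman by the prenyl-cyclisation logic; it sets out from 3 and comes back at 11. The free 4'-OH of 3 is O-alkylated with tert-butyl (2-methylbut-3-en-2-yl) carbonate and catalytic Pd(PPh3)4 in THF to give 3-{4-[(2-methylbut-3-en-2-yl)oxy]phenyl}-7-[(2-methylbut-3-yn-2-yl)oxy]-4H-chromen-4-one F1. An Eu(fod)3-catalysed aromatic Claisen rearrangement at 60 °C, which the propargylic ether on ring A should survive, gives 3-[4-hydroxy-3-(3-methylbut-2-en-1-yl)phenyl]-7-[(2-methylbut-3-yn-2-yl)oxy]-4H-chromen-4-one F2. Acid-catalysed Markovnikov cyclisation of this ortho-prenylphenol (Amberlyst-15, CH2Cl2) gives 3-(2,2-dimethyl-3,4-dihydro-2H-chromen-6-yl)-7-[(2-methylbut-3-yn-2-yl)oxy]-4H-chromen-4-one F3. Semihydrogenation over Pd/CaCO3 poisoned with Pb(OAc)2 gives 3-(2,2-dimethyl-3,4-dihydro-2H-chromen-6-yl)-7-[(2-methylbut-3-en-2-yl)oxy]-4H-chromen-4-one F4. A second Eu(fod)3-catalysed Claisen rearrangement, now on ring A and at a temperature too low for further reaction of the product, gives 11.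

Step 2. Ortho C–C bond formation may be sluggish on this poorly soluble, weakly nucleophilic phenol, and the tertiary propargylic ether may ionise under warm acid. The fallback sets out from 3 and comes back at 6. Magnesium-phenoxide-directed ortho-formylation (MgCl2, Et3N, paraformaldehyde, THF, reflux), which is base-mediated and stops at mono-substitution, gives 2-hydroxy-5-{7-[(2-methylbut-3-yn-2-yl)oxy]-4-oxo-4H-chromen-3-yl}benzaldehyde F5. Reduction of the aldehyde with NaBH4 in MeOH/THF at −20 °C, where the chromone is not yet attacked, gives 6.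

Step 6. Conjugate reduction of the hindered, electron-rich isoflavone may stall, enantio- or diastereoselection in the dynamic kinetic resolution may erode, or the silyl ether may be lost in the formate medium. The fallback replaces asymmetric catalysis by resolution; it sets out from 13 and comes back at 17. Conjugate reduction with LiBH(s-Bu)3 in THF at −78 °C gives the racemic isoflavanone 14, now isolated. Desilylation with HF·pyridine gives racemic 3-(2,2-dimethyl-3,4-dihydro-2H-chromen-6-yl)-7-hydroxy-8-(3-methylbut-2-en-1-yl)-2,3-dihydro-4H-chromen-4-one F6. Preparative HPLC on an amylose tris(3,5-dimethylphenylcarbamate) stationary phase should separate the enantiomers and deliver 17; the unwanted (3S) enantiomer is racemised with Et3N and recycled.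

**Further compounds**

F1 | step 4 | 3-{4-[(2-methylbut-3-en-2-yl)oxy]phenyl}-7-[(2-methylbut-3-yn-2-yl)oxy]-4H-chromen-4-one | C#CC(C)(C)Oc1ccc2c(c1)occ(-c1ccc(OC(C)(C)C=C)cc1)c2=O
F2 | step 4 | 3-[4-hydroxy-3-(3-methylbut-2-en-1-yl)phenyl]-7-[(2-methylbut-3-yn-2-yl)oxy]-4H-chromen-4-one | C#CC(C)(C)Oc1ccc2c(c1)occ(-c1ccc(O)c(CC=C(C)C)c1)c2=O
F3 | step 4 | 3-(2,2-dimethyl-3,4-dihydro-2H-chromen-6-yl)-7-[(2-methylbut-3-yn-2-yl)oxy]-4H-chromen-4-one | C#CC(C)(C)Oc1ccc2c(c1)occ(-c1ccc3c(c1)CCC(C)(C)O3)c2=O
F4 | step 4 | 3-(2,2-dimethyl-3,4-dihydro-2H-chromen-6-yl)-7-[(2-methylbut-3-en-2-yl)oxy]-4H-chromen-4-one | C=CC(C)(C)Oc1ccc2c(c1)occ(-c1ccc3c(c1)CCC(C)(C)O3)c2=O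
F5 | step 2 | 2-hydroxy-5-{7-[(2-methylbut-3-yn-2-yl)oxy]-4-oxo-4H-chromen-3-yl}benzaldehyde | C#CC(C)(C)Oc1ccc2c(c1)occ(-c1ccc(O)c(C=O)c1)c2=O
F6 | step 6 | racemic 3-(2,2-dimethyl-3,4-dihydro-2H-chromen-6-yl)-7-hydroxy-8-(3-methylbut-2-en-1-yl)-2,3-dihydro-4H-chromen-4-one | CC(C)=CCc1c(O)ccc2c1OCC(c1ccc3c(c1)CCC(C)(C)O3)C2=O
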